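## Retrosynthetic overview
1. Cut ring bond C2–C3. This is the Claisen (Dieckmann) cyclisation by which a type III polyketide synthase closes a C5-reduced stearoyl tetraketide. The linear precursor is a 4-hydroxy-5,7-dioxotetracosanoate, stored as its γ-lactone, which is an isomer of the target.
2. Cut C1–C2 of that diketo lactone. This is a crossed Claisen between the methyl-side enolate of nonadecan-2-one and an activated (S)-5-oxotetrahydrofuran-2-carboxylic acid. Both bonds to C2 are made in one pot ([5+1]).
3. The (S) carbinol centre is bought with the lactone acid (L-glutamic acid series). The lactone serves both as the OH protecting group and as the second acyl donor.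
4. Nonadecan-2-one comes from stearic acid and MeLi.
5. Ring order: only one ring is formed, the carbocycle, in the last step, and the bought lactone ring opens in that same step.

Assumption: the drawn enol is one tautomer of (4S)-4-hydroxy-2-stearoylcyclohexane-1,3-dione. The enol forms interconvert by proton shift, so the triketone obtained on acidification is the target (C24H42O4, one stereocentre, S).

## Route

**Step 1**
Reactants: 1 stearic acid (octadecanoic acid)
Product: 3 nonadecan-2-one, via dilithium gem-diolate 2 (not isolated)
Conditions: MeLi (2.2 equiv, Et2O), THF, 0 °C to rt, 2 h; inverse quench into ice-cold 1 M HCl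
Reagents that add atoms: methyllithium, [Li]C
Why: Organolithium addition to a lithium carboxylate (classical acid-to-methyl-ketone synthesis): the first MeLi deprotonates the acid, the second adds to the carboxylate, and gem-diolate 2 cannot collapse before the acidic quench, so addition stops at the ketone; no stereocentre is involved.

**Step 2**
Reactants: 4 (2S)-5-oxotetrahydrofuran-2-carboxylic acid
Product: 5 (5S)-5-(1H-benzotriazol-1-ylcarbonyl)dihydrofuran-2(3H)-one
Conditions: 1H-benzotriazole (1.05 equiv), DCC (1.05 equiv), CH2Cl2, 0 °C to rt; filter, crystallise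
Reagents that add atoms: 1H-benzotriazole, c1ccc2[nH]nnc2c1
Why: Carbodiimide coupling of the acid with the acidic N–H of benzotriazole gives a storable N-acylbenzotriazole whose carbonyl is far more electrophilic than the lactone carbonyl, and because no base is present and no azlactone pathway exists, the (S) centre bought with 4 is retained.

**Step 3**
Reactants: 3 nonadecan-2-one (2.1 equiv); 5 (5S)-5-(1H-benzotriazol-1-ylcarbonyl)dihydrofuran-2(3H)-one (1.0 equiv)
Product: 9 (6S)-3,6-dihydroxy-2-octadecanoylcyclohex-2-en-1-one, via lithium enolate 6 (not isolated), via diketo lactone 7 (not isolated), via hydroxy diketo ester 8 (not isolated)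
Conditions: LDA (commercial solution, 2.15 equiv), THF, −78 °C, add 3 in THF; add 5 in THF, −78 to −20 °C (the second equivalent of 6 acts as base and returns as 3); then NaOMe (3 equiv), MeOH, −20 to 50 °C; 1 M HCl to pH 2
Reagents that add atoms: none
Why: Proposed new method: this is a one-pot [5+1] double Claisen in which the kinetic methyl-side enolate 6 is C-acylated chemoselectively by the N-acylbenzotriazole at −78 °C where the lactone is inert (Katritzky-type C-acylation of ketone enolates), methoxide then reversibly unlocks the lactone of 7 to the linear ester 8 (the oxo-ester counterpart of the enzyme-bound tetraketide), and the diketonate carbon of 8 closes onto the ester in the same 6-membered Claisen cyclisation the synthase performs, the closest known reaction being the alkoxide (Dieckmann-type) cyclisation of 5,7-dioxoalkanoates to 2-acylcyclohexane-1,3-diones, with the very acidic triketone (pKa about 4) as thermodynamic sink, while the (S) centre is carried over from 4 and survives because every species bearing it under base is already an enolate anion whose carbinol C–H is no longer acidic.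

## Compound list
1 | stearic acid (octadecanoic acid) | CCCCCCCCCCCCCCCCCC(=O)O | starting material
2 | dilithium nonadecane-2,2-diolate | CCCCCCCCCCCCCCCCCC(C)([O-])[O-].[Li+].[Li+] | intermediate
3 | nonadecan-2-one | CCCCCCCCCCCCCCCCCC(C)=O | intermediate
4 | (2S)-5-oxotetrahydrofuran-2-carboxylic acid | OC(=O)[C@@H]1CCC(=O)O1 | starting material
5 | (5S)-5-(1H-benzotriazol-1-ylcarbonyl)dihydrofuran-2(3H)-one | O=C([C@@H]1CCC(=O)O1)n1nnc2ccccc12 | intermediate
6 | lithium nonadec-1-en-2-olate | CCCCCCCCCCCCCCCCCC(=C)[O-].[Li+] | intermediate
7 | (5S)-5-(3-oxoicosanoyl)dihydrofuran-2(3H)-one (in the flask as its lithium enolate) | CCCCCCCCCCCCCCCCCC(=O)CC(=O)[C@@H]1CCC(=O)O1 | intermediate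
8 | methyl (4S)-4-hydroxy-5,7-dioxotetracosanoate (in the flask as its enolate) | CCCCCCCCCCCCCCCCCC(=O)CC(=O)[C@@H](O)CCC(=O)OC | intermediate
9 | (6S)-3,6-dihydroxy-2-octadecanoylcyclohex-2-en-1-one | CCCCCCCCCCCCCCCCCC(=O)C1=C(O)CC[C@H](O)C1=O | target

## Step count and risks
Total step count: 3 (two one-step branches and one convergent step). Longest linear sequence: 2.

The steps most likely to fail are, in order, step 3, step 2 and step 1.

**Step 3.**
- Failure modes:
  - Ring closure may be slower than retro-Claisen cleavage.
  - The free hydroxyl of uncyclised 8 can give a 3(2H)-furanone on acidification.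
  - Overheating can dehydrate the product to the aromatic 2-stearoylresorcinol.
  - The ee may erode.
- Fallback: it gives up the lactone relay for a silyl-protected acyclic diester, so no free hydroxyl is present during either Claisen event. It sets out from 4 (with enolate 6 made from 3 as before) and comes back at 9.
  - Acid-catalysed methanolysis of 4 (MeOH, cat. H2SO4, reflux) gives dimethyl (2S)-2-hydroxypentanedioate F5.
  - TBSCl and imidazole in DMF convert it into dimethyl (2S)-2-[(tert-butyldimethylsilyl)oxy]pentanedioate F6.
  - Enolate 6 (2.1 equiv, THF, −78 to 0 °C) acylates either ester group. This gives methyl (4S)-4-[(tert-butyldimethylsilyl)oxy]-5,7-dioxotetracosanoate F7 and methyl (2S)-2-[(tert-butyldimethylsilyl)oxy]-5,7-dioxotetracosanoate F8.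
  - KOtBu in THF closes both regioisomers to the same ring, (6S)-6-[(tert-butyldimethylsilyl)oxy]-3-hydroxy-2-octadecanoylcyclohex-2-en-1-one F9.
  - Aqueous HF in MeCN then frees 9.

**Step 2.**
- Failure modes: 5 may be hard to free from the urea, may hydrolyse on handling, or may lose ee on storage.
- Fallback: it drops the activated donor and relies on the fact that both carbonyl groups of the C5 unit end up bonded to the same carbon, so the order of attack does not matter. It sets out from 4 and comes back at 9.
  - Esterification (MeOH, cat. TsOH, then distillation) gives methyl (2S)-5-oxotetrahydrofuran-2-carboxylate F3.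
  - F3 is added to enolate 6 (2.1 equiv, THF, −78 to 0 °C).
  - Attack at the ester carbonyl gives 7.
  - Attack at the lactone carbonyl gives methyl (2S)-2-hydroxy-5,7-dioxotetracosanoate F4.
  - The NaOMe/MeOH stage of step 3 cyclises both to 9.

**Step 1.**
- Failure modes: lithium stearate is poorly soluble, so conversion may be incomplete, and a slow quench gives the tertiary alcohol by over-addition.
- Fallback: it replaces organometallic addition by a malonate-type decarboxylative acylation. It sets out from 1 and comes back at 3.
  - SOCl2 converts 1 into stearoyl chloride F1.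
  - F1 C-acylates Meldrum's acid (pyridine, CH2Cl2, 0 °C) to give 5-(1-hydroxyoctadecylidene)-2,2-dimethyl-1,3-dioxane-4,6-dione F2.
  - Refluxing aqueous acetic acid hydrolyses F2 and decarboxylates it twice to give 3.

## Further compounds
F1 | step 1 | stearoyl chloride (octadecanoyl chloride) | CCCCCCCCCCCCCCCCCC(=O)Cl
F2 | step 1 | 5-(1-hydroxyoctadecylidene)-2,2-dimethyl-1,3-dioxane-4,6-dione | CCCCCCCCCCCCCCCCCC(O)=C1C(=O)OC(C)(C)OC1=O
F3 | step 2 | methyl (2S)-5-oxotetrahydrofuran-2-carboxylate | COC(=O)[C@@H]1CCC(=O)O1
F4 | step 2 | methyl (2S)-2-hydroxy-5,7-dioxotetracosanoate | CCCCCCCCCCCCCCCCCC(=O)CC(=O)CC[C@H](O)C(=O)OC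
F5 | step 3 | dimethyl (2S)-2-hydroxypentanedioate | COC(=O)CC[C@H](O)C(=O)OC
F6 | step 3 | dimethyl (2S)-2-[(tert-butyldimethylsilyl)oxy]pentanedioate | COC(=O)CC[C@H](O[Si](C)(C)C(C)(C)C)C(=O)OC
F7 | step 3 | methyl (4S)-4-[(tert-butyldimethylsilyl)oxy]-5,7-dioxotetracosanoate | CCCCCCCCCCCCCCCCCC(=O)CC(=O)[C@@H](O[Si](C)(C)C(C)(C)C)CCC(=O)OC
F8 | step 3 | methyl (2S)-2-[(tert-butyldimethylsilyl)oxy]-5,7-dioxotetracosanoate | CCCCCCCCCCCCCCCCCC(=O)CC(=O)CC[C@H](O[Si](C)(C)C(C)(C)C)C(=O)OC
F9 | step 3 | (6S)-6-[(tert-butyldimethylsilyl)oxy]-3-hydroxy-2-octadecanoylcyclohex-2-en-1-one | CCCCCCCCCCCCCCCCCC(=O)C1=C(O)CC[C@H](O[Si](C)(C)C(C)(C)C)C1=O
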